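Atoms carry the numbers of the target SMILES (C1–C8, O9, C10–C20, O21, C22–C28, O29, O30, C31–C34). Compounds are numbered 1–45 in the order in which they appear in the steps.

## Analysis of the target

The target is hexacyclic. A 2,2-dimethylcyclobutane (C14–C17) is trans-fused to a nine-membered carbocycle (C2–C5, C10, C12–C15) that carries the exocyclic methylene C1=C2. Dihydropyran ring D (C5, C6, C7, C8, O9, C10) is cis-fused to the nine-membered ring (H-5 and CH3-11 on the same side). Ring D shares its enol-ether bond C7=C8 with cyclopentenone ring C (C7, C8, C20, C22, C33), the end ring of a linear cis-anti-cis triquinane with ring B (C22, C23, C24, C32, C33) and ring A (C24, C25, C26, C31, C32).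

There are nine stereocentres: 5R, 10R, 14S, 15R in the caryophyllane half and 22R, 24S, 26S, 32R, 33S in the triquinane half. C26 and C33 are quaternary carbons and C10 is a tertiary ether. In the A/B bicycle H-24 and H-32 are cis on the convex face, the C26 carboxyl is convex and its methyl concave, and the C33 methyl is concave, so ring C sits on the convex side, anti to ring A.

The cyclobutane has the configuration opposite to that of natural (−)-β-caryophyllene, and the pyran fusion is cis, so this half cannot be taken from the chiral pool. The two halves are too far apart to control each other, which forces a convergent plan in which each half is made enantioselectively.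

Sensitive features are the exocyclic alkene next to the strained cyclobutane (isomerisation or ring expansion under acid), the α-alkoxy enone, the epimerisable C22 and the free acid. The hard problems are the nine-membered ring, the two quaternary carbons and the diastereotopic pair of one-carbon groups on C26.

The strategy rests on rings A and B: a bicyclo[3.3.0]octane whose C26 bears two one-carbon groups and whose C33 bears a methyl next to C22, the carbon that must bind the C20 carbonyl. That is the substitution pattern of a (2+2+1) adduct of an allyl/butynyl malonate with CO.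

## Retrosynthetic reasoning

**45 to 44.** The acid is released last from methyl ester 44, so that no free carboxyl passes through organometallic, radical or Lewis-acid steps.

**44 to 43 (cut C7–C33).** Ring C is opened at the bond between the enol-ether carbon C7 and the quaternary C33, giving cross-conjugated dienone 43. The forward Nazarov closure makes the quaternary centre on a ring-B alkene whose two faces are differentiated by ring A. C7 returns to sp2, so only the face of C33 matters. C22 is then set by protonation to the only strain-free (cis) ring fusion.

**43 to 16 + 42 + 6 (cut C20–C22 and C20–C8).** Removing the carbonyl carbon separates the two halves at a point where neither has to control the other. Enol triflate 16, stannane 42 and carbon monoxide 6 are joined by a carbonylative cross-coupling. This uses the ketone that the ring-forming step leaves on C22.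

**16 to 15 to 8 to 7.** The triflate comes from ketone 15 by enolisation towards the methyl-bearing C33. Ketone 15 derives from diester 8 by turning the concave ester into a methyl group and keeping the convex one. In the folded cis-bicycle the two esters differ strongly in accessibility. Diester 8 is the hydrogenation product of enone 7; hydrogen enters from the face of H-24 and fixes C32.

**7 to 5 + 6 (cut C24–C32, C22–C23, C22–C33).** All three bonds of the cyclopentenone and the ring-A bond are cut at once, leading to enyne 5 and carbon monoxide 6. This is the one place where two rings and the first stereocentre of the half can be made in a single catalytic, enantioselective step from an achiral substrate. Enyne 5 is two alkylations away from malonate 1 with bromides 2 and 4.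

**42 to 40 to 38 to 37 (cut C2–C3).** The stannane is the enol derivative of δ-lactone 40, so ring D can travel as a robust lactone. The nine-membered ring is cut next to the exocyclic alkene. Closing it by addition of a C2 alkenyl–metal species to a C3 aldehyde (37 to 38) installs C1=C2 in the ring-forming step. The extra hydroxyl on C3 is then removed by allylic reduction.

**37 to 35 to 30 to 29 to 28 (C5–C4, C10–O9, C6–C7).** C5 and C10 are set on an open chain, before any medium ring exists. Asymmetric epoxidation of Z-allylic alcohol 28 gives 29. An allyl nucleophile opens 29 at C5 with inversion to give 30. This sequence fixes the cis H-5/CH3-11 relation by reagent control and stereospecific substitution. The primary alcohol (C6) is extended by two carbons and closed onto the tertiary hydroxyl to give lactone 35. The allyl group supplies C4 and, after cleavage, the C3 aldehyde.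

**28 to 24 + 26 (cut C12–C10).** An sp3–sp2 coupling between the hydroborated vinyl group of cyclobutane 24 and Z-iodide 26 (from alkynol 25) fixes the alkene geometry that the epoxide needs.

**24 to 23 to 21 to 19 to 17 + 18.** The trans-cyclobutane is traced to a five-membered ring by ring contraction of diazoketone 21. C14 is the β-carbon of enone 17 and is set by catalytic asymmetric conjugate addition of vinyl donor 18. C15 is α to a carbonyl after contraction and is corrected by equilibration.

## Alternatives that were turned down

**Alternative 1:** The nine-membered ring is cut at C3–C4 and traced to eleven-membered allylic lactone A2. In the forward sense the silyl ketene acetal of A2 (LiN(iPr)2, Me3SiCl) undergoes an Ireland–Claisen rearrangement that forms C3–C4, moves the alkene to the exocyclic C2=C1 position and contracts the ring to acid A1.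

- For: closing an eleven-membered lactone is easier than closing a nine-membered carbocycle directly, the exocyclic methylene arrives in the same step without redox adjustment, and the dihydropyran is already in place.
- Against: the carboxyl on C4 is not in the target and has to be removed by radical decarboxylation next to an enol ether and an allylic system. The C4 stereocentre is made and then discarded. A2 already demands the cyclobutane, the cis-fused pyran and C5/C10. Nothing of the triquinane is addressed.
- Comparison: on the medium-ring closure it is stronger than the cyclisation of 37 used here and would save steps 28 and 29. The chosen plan offers instead a key step that makes two rings, three skeletal bonds and the controlling stereocentre of the triquinane half from a two-step substrate. Its risk is tested at once, and the medium ring is left to established chemistry with a fallback.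

**Alternative 2:** The cyclobutane is cut at C14–C15 and C16–C17, back to geranyl acetate A4 and trifluoroethyl buta-2,3-dienoate A5. Under a chiral oxazaborolidine–AlBr3 Lewis acid the allenoate adds across the distal trisubstituted alkene of A4 to give alkylidenecyclobutane A3.

- For: ten caryophyllane carbons come from a commodity terpene, with the C10 methyl, the C5=C10 alkene and an allylic oxygen ready for reagent-controlled epoxidation. C14 is set catalytically. It reaches a stage comparable to 28 in fewer operations than steps 13–19.
- Against: hydrogenation of the exocyclic enoate delivers hydrogen anti to the C14 chain, giving the cis cyclobutane, and C15 is then β to the ester and cannot be equilibrated until C2 becomes a ketone. C2 lacks C1 and the ester carbon must become C3 and be joined to C4, so the medium ring is still unsolved. The triquinane is untouched.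
- Comparison: it is stronger in step economy for chain plus cyclobutane. The chosen plan corrects C15 by simple equilibration α to an ester (step 16) and puts its one high-risk step on the half that carries five stereocentres and both quaternary carbons.

**Alternative 3:** The cyclobutane is cut at C14–C17 and C15–C16, back to cyclohex-2-enone A7 and isobutylene A8. Irradiation of A7 bound to a chiral oxazaborolidine–AlBr3 Lewis acid in the presence of A8 gives trans-fused ketone A6.

- For: one step from two commodity chemicals sets both cyclobutane stereocentres and the gem-dimethyl group. The ketone maps onto C2 and opens the classical ring-expansion logic to nine-membered ketones. No other entry to the four-membered ring is as short; steps 13–16 here need four operations.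
- Against: the Lewis acid is needed in large amount at low temperature against an uncatalysed background reaction, and regio- and cis/trans isomers form. The ring expansions that are known to work deliver a C5=C10 alkene inside the nine-membered ring, and oxygen at C10 and carbon at C5 would then have to be added to one face of a conformationally mobile medium ring. C5 and C10 would be under substrate control of uncertain sense. The triquinane is untouched.
- Comparison: the chosen plan is longer on the cyclobutane but fixes C5 and C10 on an open chain by reagent control (steps 20, 21). It spends its key step on a ring system for which enantiocontrol, regiochemistry and ring fusion follow from one well-understood catalytic cycle.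

Key step: step 3

**Remarks on the chemistry (assumptions):**
- (R)-BINAP is taken as the hand that gives (3aR)-7 in step 3; if the first run shows the opposite sense, (S)-BINAP is used and nothing else changes.
- C33 in 8–15 is epimerisable and is made trigonal in step 12; it is drawn as formed by hydrogenation, and either epimer serves.
- Compounds 38 and 39 are carried as mixtures at C3, which becomes CH2 in step 29.

## Route

**Step 1**
Reactants: 1 dimethyl malonate; 2 allyl bromide
Product: 3 dimethyl 2-allylmalonate
Conditions: NaH (1.0 equiv), 1 (1.5 equiv), THF, 0 °C to rt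
Reagents that add atoms: none
Why: Malonate alkylation (SN2 of the sodium enolate on a primary allylic bromide); excess malonate suppresses dialkylation.

**Step 2**
Reactants: 3 dimethyl 2-allylmalonate; 4 1-bromobut-2-yne
Product: 5 dimethyl 2-allyl-2-(but-2-yn-1-yl)malonate
Conditions: NaH, THF, 0 °C to rt
Reagents that add atoms: none
Why: Second malonate alkylation with a reactive propargylic bromide; it gives the standard malonate-tethered 1,6-enyne with a methyl-capped alkyne.

**Step 3**
Reactants: 5 dimethyl 2-allyl-2-(but-2-yn-1-yl)malonate; 6 carbon monoxide
Product: 7 dimethyl (3aR)-6-methyl-5-oxo-3,3a,4,5-tetrahydropentalene-2,2(1H)-dicarboxylate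
Conditions: [RhCl(CO)2]2 (3 mol %), (R)-BINAP (9 mol %), AgOTf (12 mol %), CO (1 atm), THF, 80–90 °C
Reagents that add atoms: none
Why: A cationic monovalent rhodium–BINAP complex (from [RhCl(CO)2]2, the bisphosphine and AgOTf) binds the alkyne and alkene of 5; oxidative cyclisation to a rhodacyclopentene forms C24–C32 and closes ring A in a 5-exo sense through the three-atom malonate tether. Migratory insertion of CO and reductive elimination then form C22–C23 and C22–C33 and close ring B as the 2-methylcyclopentenone, a formal (2+2+1) cycloaddition. The closest known reaction type is the rhodium–bisphosphine catalysed asymmetric intramolecular Pauson–Khand reaction of malonate- and heteroatom-tethered 1,6-enynes, of which 5 is a typical member. C24, the only new stereocentre, is set when the chiral P–Rh–P pocket selects one enantioface of the allyl alkene in the oxidative cyclisation; C32 and C33 stay trigonal. The step needs enantioselectivity and selectivity for carbonylation over CO-free cycloisomerisation to a 1,4-diene: the first rests on the rigid chelating ligand and the gem-diester preorganisation (Thorpe–Ingold effect), the second on keeping CO near one atmosphere, enough for insertion without saturating the metal. The methyl cap prevents alkyne oligomerisation and places the methyl on C33, next to the C22 carbonyl that is needed later.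

**Step 4**
Reactants: 7 enone diester
Product: 8 dimethyl (3aR,4R,6aR)-4-methyl-5-oxohexahydropentalene-2,2(1H)-dicarboxylate (cis-fused; C32 R)
Conditions: H2 (3 atm), 10% Pd/C, EtOAc, rt
Reagents that add atoms: none
Why: Heterogeneous syn hydrogenation of the tetrasubstituted enone from the face that carries H-24 sets C32 cis to C24 (the only strain-free fusion of a bicyclo[3.3.0]octane). The C33 methyl ends up on the concave face, but this centre is not kept.

**Step 5**
Reactants: 8 keto diester
Product: 9 1,3-dioxolane ketal of 8 at C22
Conditions: Me3SiOCH2CH2OSiMe3, Me3SiOTf (cat.), CH2Cl2, −78 to −20 °C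
Reagents that add atoms: 1,2-bis(trimethylsilyloxy)ethane, C[Si](C)(C)OCCO[Si](C)(C)C
Why: Aprotic ketalisation with the bis-silyl ether protects the ketone against hydride without transesterifying the methyl esters; the inward oxygen of the dioxolane also fills the concave pocket in front of the concave ester.

**Step 6**
Reactants: 9 ketal diester
Product: 10 ketal mono-acid (convex carboxyl C28 free, concave CO2Me kept; C26 now stereogenic)
Conditions: KOH (1.05 equiv), MeOH/THF/H2O, 0 °C to rt; then aq. KHSO4 to pH 3, 0 °C
Reagents that add atoms: potassium hydroxide, [K+].[OH-]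
Why: Saponification of a gem-diester responds to sterics: the convex ester is open, the concave one is shielded by ring B and the dioxolane, so hydroxide should attack the convex carbonyl (substrate control of C26). The resulting carboxylate deactivates the geminal ester, so hydrolysis stops at the half-ester.

**Step 7**
Reactants: 10 ketal mono-acid
Product: 11 ketal hydroxy acid (concave CH2OH at C27, convex CO2H)
Conditions: LiBHEt3 (3.5 equiv), THF, 0 °C to rt; then aq. KHSO4
Reagents that add atoms: none
Why: Chemoselective hydride reduction: the reagent deprotonates the acid to an inert lithium carboxylate and reduces only the methyl ester; C26 is untouched.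

**Step 8**
Reactants: 11 ketal hydroxy acid
Product: 12 ketal hydroxy methyl ester (convex CO2Me, concave CH2OH)
Conditions: MeI, KHCO3, DMF, rt
Reagents that add atoms: iodomethane, CI
Why: O-alkylation of the carboxylate under weakly basic conditions; the neopentyl alcohol is not alkylated and no strongly basic alkoxide (retro-aldol risk) is formed.

**Step 9**
Reactants: 12 ketal hydroxy methyl ester
Product: 13 O-(imidazol-1-ylcarbonothioyl) derivative of 12
Conditions: 1,1'-thiocarbonyldiimidazole, DMAP (cat.), ClCH2CH2Cl, 70 °C
Reagents that add atoms: 1,1'-thiocarbonyldiimidazole, S=C(n1ccnc1)n1ccnc1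
Why: Neutral thioacylation of the hindered primary alcohol sets up radical deoxygenation (first stage of the Barton–McCombie sequence).

**Step 10**
Reactants: 13 thiocarbonyl derivative
Product: 14 ketal of methyl 2,4-dimethyl-5-oxooctahydropentalene-2-carboxylate (C26: concave CH3, convex CO2Me)
Conditions: Bu3SnH, AIBN, toluene, 110 °C
Reagents that add atoms: none
Why: Barton–McCombie deoxygenation; the primary neopentyl radical is trapped by the stannane faster than it can rearrange, turning the concave carboxyl carbon into the C27 methyl without touching C26.

**Step 11**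
Reactants: 14 ketal ester
Product: 15 methyl (2S,3aR,4R,6aR)-2,4-dimethyl-5-oxooctahydropentalene-2-carboxylate
Conditions: pyridinium p-toluenesulfonate, acetone/H2O, 55 °C
Reagents that add atoms: water, O
Why: Mild acid-catalysed transketalisation frees the C22 ketone; the ester and C24, C26, C32 are inert, and epimerisation at C33 is without consequence.

**Step 12**
Reactants: 15 keto ester
Product: 16 methyl (2S,3aR,6aR)-2,4-dimethyl-5-(trifluoromethanesulfonyloxy)-1,2,3,3a,6,6a-hexahydropentalene-2-carboxylate (C22=C33 enol triflate)
Conditions: Tf2O, 2,6-di-tert-butyl-4-methylpyridine, CH2Cl2, 0 °C to rt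
Reagents that add atoms: trifluoromethanesulfonic anhydride, O=S(=O)(OS(=O)(=O)C(F)(F)F)C(F)(F)F
Why: O-triflation under equilibrating conditions with a hindered pyridine favours the more substituted enol, giving the tetrasubstituted C22=C33 triflate; the minor C22=C23 isomer is separable.

**Step 13**
Reactants: 17 4,4-dimethylcyclopent-2-en-1-one; 18 potassium vinyltrifluoroborate
Product: 19 (3R)-3-ethenyl-4,4-dimethylcyclopentan-1-one
Conditions: [Rh(cod)2]BF4 (3 mol %), (R)-BINAP (3.3 mol %), toluene/H2O, 100 °C
Reagents that add atoms: none
Why: Rhodium–bisphosphine catalysed asymmetric 1,4-addition of an alkenylboron reagent to a cyclic enone; (R)-BINAP directs the vinyl group to the enone face that gives 3R, which becomes C14.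

**Step 14**
Reactants: 19 (3R)-3-ethenyl-4,4-dimethylcyclopentan-1-one
Product: 20 (3R)-3-ethenyl-2-(hydroxymethylidene)-4,4-dimethylcyclopentan-1-one
Conditions: NaH, HCO2Et, EtOH (cat.), THF, 0 °C to rt; then aq. HCl
Reagents that add atoms: ethyl formate, CCOC=O
Why: Reversible Claisen formylation goes to the α-carbon next to C14; the other α-carbon is neopentylic, flanked by the gem-dimethyl carbon. This marks the position that must carry the diazo group.

**Step 15**
Reactants: 20 hydroxymethylene ketone
Product: 21 (3R)-2-diazo-3-ethenyl-4,4-dimethylcyclopentan-1-one
Conditions: 4-acetamidobenzenesulfonyl azide, Et3N, MeCN, 0 °C to rt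
Reagents that add atoms: 4-acetamidobenzenesulfonyl azide, CC(=O)Nc1ccc(cc1)S(=O)(=O)N=[N+]=[N-]
Why: Deformylative (Regitz) diazo transfer places the diazo group regiospecifically on the formylated carbon.

**Step 16**
Reactants: 21 diazo ketone
Product: 23 methyl (1R,2S)-2-ethenyl-3,3-dimethylcyclobutane-1-carboxylate (trans), via cis ester 22 (not isolated)
Conditions: hν (medium-pressure Hg lamp, Pyrex), MeOH, 0 °C; then NaOMe (0.3 equiv), MeOH, 50 °C
Reagents that add atoms: methanol, CO
Why: Photochemical Wolff rearrangement of the s-cis-locked cyclic diazoketone contracts the ring (the neopentylic CH2 migrates) and methanol traps the ketene. Kinetic protonation gives mainly the cis ester, and methoxide equilibrates the α-centre (C15) to the more stable trans isomer; C14 is not enolisable and is retained.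

**Step 17**
Reactants: 23 trans ester
Product: 24 (1R,2S)-2-ethenyl-N-methoxy-N,3,3-trimethylcyclobutane-1-carboxamide
Conditions: MeNHOMe·HCl, i-PrMgCl, THF, −20 °C
Reagents that add atoms: N,O-dimethylhydroxylamine hydrochloride, CNOC.Cl
Why: Aminolysis of the ester by the magnesium amide gives an acyl group that tolerates borane, titanium and copper reagents and is later converted cleanly to the methyl ketone; the trans configuration is the thermodynamic one and is kept.

**Step 18**
Reactants: 25 but-2-yn-1-ol
Product: 26 (Z)-3-iodobut-2-en-1-ol
Conditions: NaAlH2(OCH2CH2OMe)2, THF, 0 °C to rt; EtOAc; then I2, −78 °C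
Reagents that add atoms: iodine, II
Why: Alkoxide-directed trans-hydroalumination of the propargylic alcohol places aluminium on C3; iodinolysis with retention gives the Z-iodide (I cis to CH2OH).

**Step 19**
Reactants: 24 vinylcyclobutane amide; 26 (Z)-3-iodobut-2-en-1-ol
Product: 28 (1R,2S)-2-[(3Z)-5-hydroxy-3-methylpent-3-en-1-yl]-N-methoxy-N,3,3-trimethylcyclobutane-1-carboxamide, via alkylborane 27 (not isolated)
Conditions: 9-BBN, THF, 0 °C to rt; then H2O, 26, Pd(dppf)Cl2 (5 mol %), AsPh3, Cs2CO3, DMF, rt
Reagents that add atoms: 9-borabicyclo[3.3.1]nonane, B1C2CCCC1CCC2 (boron is carried only in 27)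
Why: Anti-Markovnikov hydroboration of the monosubstituted alkene followed by B-alkyl Suzuki–Miyaura coupling forms C12–C10 with retention of the iodide geometry, so C12 ends cis to the hydroxymethyl carbon C6.

**Step 20**
Reactants: 28 Z-allylic alcohol
Product: 29 (1R,2S)-2-{2-[(2R,3S)-3-(hydroxymethyl)-2-methyloxiran-2-yl]ethyl}-N-methoxy-N,3,3-trimethylcyclobutane-1-carboxamide
Conditions: Ti(OiPr)4 (10 mol %), L-(+)-diethyl tartrate (12 mol %), t-BuOOH, 4 Å molecular sieves, CH2Cl2, −20 °C
Reagents that add atoms: tert-butyl hydroperoxide, CC(C)(C)OO
Why: Sharpless asymmetric epoxidation; with the L-(+)-tartrate a Z-trisubstituted allylic alcohol of this type gives the (2S,3R)-epoxy alcohol, which sets C10 (R, final) and C5 (to be inverted) by reagent control, independently of the remote cyclobutane.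

**Step 21**
Reactants: 29 epoxy alcohol
Product: 30 (1R,2S)-2-[(3R,4R)-3-hydroxy-4-(hydroxymethyl)-3-methylhept-6-en-1-yl]-N-methoxy-N,3,3-trimethylcyclobutane-1-carboxamide
Conditions: allylMgBr (6 equiv), CuI (3 equiv), THF/Me2S, −78 to −30 °C
Reagents that add atoms: allylmagnesium bromide, C=CC[Mg]Br
Why: Copper-mediated SN2 opening of a 3,3-disubstituted 2,3-epoxy alcohol: C10 is fully substituted, so the allyl copper reagent enters at C5 anti to the C–O bond. Inversion at C5 with retention at C10 gives the relative configuration that becomes the cis pyran fusion; stoichiometric copper keeps free Grignard reagent away from the N-methoxy-N-methylamide.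

**Step 22**
Reactants: 30 diol amide
Product: 31 1-{(1R,2S)-2-[(3R,4R)-3-hydroxy-4-(hydroxymethyl)-3-methylhept-6-en-1-yl]-3,3-dimethylcyclobutyl}ethan-1-one
Conditions: MeMgBr (5 equiv), THF, 0 °C
Reagents that add atoms: methylmagnesium bromide, C[Mg]Br
Why: Addition to the N-methoxy-N-methylamide stops at the chelated tetrahedral adduct and gives the methyl ketone (C2, C1) on work-up; the two alkoxides only consume reagent.

**Step 23**
Reactants: 31 keto diol
Product: 33 methyl E-enoate (C6=C7–C8O2Me; C10–OH free), via aldehyde 32 (not isolated)
Conditions: TEMPO (10 mol %), PhI(OAc)2, CH2Cl2, rt; then Ph3P=CHCO2Me, rt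
Reagents that add atoms: methyl (triphenyl-λ5-phosphanylidene)acetate, COC(=O)C=P(c1ccccc1)(c1ccccc1)c1ccccc1
Why: Nitroxyl-catalysed oxidation is selective for the primary alcohol, and the β-hydroxy aldehyde is trapped in the same flask by the stabilised, non-basic Wittig reagent, so neither retro-aldol cleavage nor epimerisation at C5 has time to occur; the ketone does not react with this ylide.

**Step 24**
Reactants: 33 E-enoate
Product: 35 δ-lactone (O9–C8(=O)–C7–C6–C5–C10; allyl on C5; methyl and the cyclobutylethyl chain on C10), via hydroxy ester 34 (not isolated)
Conditions: [(Ph3P)CuH]6, wet benzene, rt; then camphorsulfonic acid (cat.), 50 °C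
Reagents that add atoms: none
Why: The phosphine-stabilised copper hydride reduces only the conjugated alkene (isolated alkene and saturated ketone are inert). The resulting δ-hydroxy ester lactonises under mild acid, forming O9–C8 and ring D at the lactone oxidation level with C5 and C10 unchanged.

**Step 25**
Reactants: 35 keto lactone
Product: 36 alkenyl triflate (C15–C2(OTf)=C1H2) of 35
Conditions: KN(SiMe3)2 (1.05 equiv), THF, −78 °C; then PhNTf2
Reagents that add atoms: N-phenylbis(trifluoromethanesulfonimide), O=S(=O)(N(c1ccccc1)S(=O)(=O)C(F)(F)F)C(F)(F)F
Why: Kinetic deprotonation takes the methyl group of the ketone, which is several pK units more acidic than the lactone α-CH2 and less hindered than the cyclobutyl C–H; O-triflation gives the 1,1-disubstituted alkenyl triflate that carries the future exocyclic methylene.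

**Step 26**
Reactants: 36 allyl triflate lactone
Product: 37 aldehyde (C3 = CHO) of 36
Conditions: OsO4 (2 mol %), NaIO4, 2,6-lutidine, dioxane/H2O, rt
Reagents that add atoms: osmium tetroxide, O=[Os](=O)(=O)=O; sodium periodate, [Na+].[O-]I(=O)(=O)=O
Why: Lemieux–Johnson cleavage: the electrophilic osmium reagent attacks the electron-rich monosubstituted alkene and leaves the electron-poor alkenyl triflate; the aldehyde has no α-stereocentre.

**Step 27**
Reactants: 37 aldehyde alkenyl triflate
Product: 38 nine-membered allylic alcohol (C2(=C1H2)–C3H(OH); lactone intact; C3 epimers)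
Conditions: CrCl2 (8 equiv), NiCl2 (2 mol %), DMF, rt, slow addition to 2 mM
Reagents that add atoms: none
Why: Intramolecular Nozaki–Hiyama–Kishi reaction: nickel inserts into the C–OTf bond, transmetalation gives an alkenylchromium species that adds only to the aldehyde (lactone untouched). This forms C2–C3 and the nine-membered ring between two rings that preorganise the chain; C14 and C15 are unaffected and the C3 configuration is irrelevant.

**Step 28**
Reactants: 38 allylic alcohol
Product: 39 methyl carbonate of 38
Conditions: ClCO2Me, pyridine, DMAP (cat.), CH2Cl2, 0 °C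
Reagents that add atoms: methyl chloroformate, COC(=O)Cl
Why: Acylation of the secondary allylic alcohol gives the leaving group for ionisation by zerovalent palladium.

**Step 29**
Reactants: 39 allylic carbonate
Product: 40 lactone with exocyclic methylene (C3 = CH2)
Conditions: Pd(OAc)2 (5 mol %), n-Bu3P (20 mol %), HCO2NH4, dioxane, 90 °C
Reagents that add atoms: none
Why: Palladium-catalysed formate reduction of the allylic carbonate (Tsuji reduction): the π-allyl complex (C1–C2–C3) takes hydride from the palladium formate at the more substituted terminus C3, which leaves the less substituted, exocyclic C1=C2 alkene.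

**Step 30**
Reactants: 40 lactone
Product: 41 ketene acetal triflate (C7=C8(OTf)–O9) of 40
Conditions: KN(SiMe3)2, PhNTf2, THF/DMPU, −78 °C; used at once
Reagents that add atoms: N-phenylbis(trifluoromethanesulfonimide), O=S(=O)(N(c1ccccc1)S(=O)(=O)C(F)(F)F)C(F)(F)F
Why: The lactone α-CH2 is now the only acidic site; O-triflation of the enolate gives the cyclic ketene acetal triflate with the C7=C8 double bond in place.

**Step 31**
Reactants: 41 ketene acetal triflate
Product: 42 6-(trimethylstannyl)-3,4-dihydro-2H-pyran fused to the caryophyllane skeleton (Sn on C8)
Conditions: (Me3Sn)2, Pd(PPh3)4 (5 mol %), LiCl, THF, 65 °C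
Reagents that add atoms: hexamethylditin, C[Sn](C)(C)[Sn](C)(C)C
Why: Palladium-catalysed stannylation of an enol triflate with a distannane (oxidative addition, Sn–Sn transmetalation, reductive elimination) gives the α-alkoxy alkenylstannane under neutral conditions.

**Step 32**
Reactants: 16 enol triflate; 42 stannane; 6 carbon monoxide
Product: 43 cross-conjugated dienone C7=C8(O9)–C20(=O)–C22=C33
Conditions: Pd(PPh3)4 (8 mol %), LiCl, CO (3 atm), THF, 55 °C
Reagents that add atoms: none
Why: Carbonylative Stille coupling: oxidative addition of the tetrasubstituted enol triflate, CO insertion to the acyl palladium species and transmetalation from the electron-rich alkenylstannane form C20–C22 and C20–C8. Mild CO pressure favours insertion over direct coupling, and no stereocentre is touched.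

**Step 33**
Reactants: 43 dienone
Product: 44 methyl ester of the target
Conditions: Sc(OTf)3 (15 mol %), 2,6-di-tert-butyl-4-methylpyridine (20 mol %), ClCH2CH2Cl, 25–45 °C
Reagents that add atoms: none
Why: Nazarov cyclisation of a 2-alkoxy dienone: the Lewis acid chelates O21 and O9, and conrotatory 4π closure forms C7–C33 on the convex face of the A/B bicycle, anti to ring A, which puts the C33 methyl on the concave side. Proton loss from C7 restores the C7=C8 enol ether and the enol is protonated at C22 to the cis B/C fusion. The hindered pyridine shuttles protons but keeps free strong acid away from the exocyclic alkene.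

**Step 34**
Reactants: 44 methyl ester
Product: 45 target acid (CNP0483070.1)
Conditions: LiOH, THF/MeOH/H2O, 50 °C; then aq. KHSO4 to pH 4, 0 °C
Reagents that add atoms: lithium hydroxide, [Li+].[OH-]
Why: Saponification of the convex, accessible methyl ester; C22 is the only enolisable stereocentre and already has the thermodynamic cis configuration, and the cold, brief acidification spares the exocyclic alkene.

## Compound list

1 | dimethyl malonate | COC(=O)CC(=O)OC | starting material
2 | allyl bromide | C=CCBr | starting material
3 | dimethyl 2-allylmalonate | C=CCC(C(=O)OC)C(=O)OC | intermediate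
4 | 1-bromobut-2-yne | CC#CCBr | starting material
5 | dimethyl 2-allyl-2-(but-2-yn-1-yl)malonate | C=CCC(CC#CC)(C(=O)OC)C(=O)OC | intermediate
6 | carbon monoxide | [C-]#[O+] | starting material
7 | dimethyl (3aR)-6-methyl-5-oxo-3,3a,4,5-tetrahydropentalene-2,2(1H)-dicarboxylate | CC1=C2CC(C(=O)OC)(C(=O)OC)C[C@@H]2CC1=O | intermediate
8 | dimethyl (3aR,4R,6aR)-4-methyl-5-oxohexahydropentalene-2,2(1H)-dicarboxylate | O=C1C[C@H]2CC(C(=O)OC)(C(=O)OC)C[C@H]2[C@H]1C | intermediate
9 | 1,3-dioxolane ketal of 8 | O1CCOC12C[C@H]3CC(C(=O)OC)(C(=O)OC)C[C@H]3[C@H]2C | intermediate
10 | ketal mono-acid, convex CO2H and concave CO2Me on C26 | O1CCOC12C[C@H]3C[C@](C(=O)OC)(C(=O)O)C[C@H]3[C@H]2C | intermediate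
11 | ketal hydroxy acid, concave CH2OH and convex CO2H | O1CCOC12C[C@H]3C[C@](CO)(C(=O)O)C[C@H]3[C@H]2C | intermediate
12 | ketal hydroxy methyl ester | O1CCOC12C[C@H]3C[C@](CO)(C(=O)OC)C[C@H]3[C@H]2C | intermediate
13 | O-(imidazol-1-ylcarbonothioyl) derivative of 12 | O1CCOC12C[C@H]3C[C@](COC(=S)n4ccnc4)(C(=O)OC)C[C@H]3[C@H]2C | intermediate
14 | ketal ester with concave CH3 and convex CO2Me on C26 | O1CCOC12C[C@H]3C[C@](C)(C(=O)OC)C[C@H]3[C@H]2C | intermediate
15 | methyl (2S,3aR,4R,6aR)-2,4-dimethyl-5-oxooctahydropentalene-2-carboxylate | O=C1C[C@H]2C[C@](C)(C(=O)OC)C[C@H]2[C@H]1C | intermediate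
16 | methyl (2S,3aR,6aR)-2,4-dimethyl-5-(trifluoromethanesulfonyloxy)-1,2,3,3a,6,6a-hexahydropentalene-2-carboxylate | FC(F)(F)S(=O)(=O)OC1=C(C)[C@@H]2C[C@@](C)(C(=O)OC)C[C@@H]2C1 | intermediate
17 | 4,4-dimethylcyclopent-2-en-1-one | CC1(C)CC(=O)C=C1 | starting material
18 | potassium vinyltrifluoroborate | C=C[B-](F)(F)F.[K+] | starting material
19 | (3R)-3-ethenyl-4,4-dimethylcyclopentan-1-one | C=C[C@H]1CC(=O)CC1(C)C | intermediate
20 | (3R)-3-ethenyl-2-(hydroxymethylidene)-4,4-dimethylcyclopentan-1-one | C=C[C@H]1C(=CO)C(=O)CC1(C)C | intermediate
21 | (3R)-2-diazo-3-ethenyl-4,4-dimethylcyclopentan-1-one | C=C[C@H]1C(=[N+]=[N-])C(=O)CC1(C)C | intermediate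
22 | methyl (1S,2S)-2-ethenyl-3,3-dimethylcyclobutane-1-carboxylate (cis) | COC(=O)[C@H]1CC(C)(C)[C@H]1C=C | intermediate
23 | methyl (1R,2S)-2-ethenyl-3,3-dimethylcyclobutane-1-carboxylate (trans) | COC(=O)[C@@H]1CC(C)(C)[C@H]1C=C | intermediate
24 | (1R,2S)-2-ethenyl-N-methoxy-N,3,3-trimethylcyclobutane-1-carboxamide | CON(C)C(=O)[C@@H]1CC(C)(C)[C@H]1C=C | intermediate
25 | but-2-yn-1-ol | CC#CCO | starting material
26 | (Z)-3-iodobut-2-en-1-ol | C/C(I)=C/CO | intermediate
27 | B-alkyl-9-borabicyclo[3.3.1]nonane from 24 (boron on C12) | CON(C)C(=O)[C@@H]1CC(C)(C)[C@H]1CCB1C2CCCC1CCC2 | intermediate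
28 | (1R,2S)-2-[(3Z)-5-hydroxy-3-methylpent-3-en-1-yl]-N-methoxy-N,3,3-trimethylcyclobutane-1-carboxamide | CON(C)C(=O)[C@@H]1CC(C)(C)[C@H]1CC/C(C)=C\CO | intermediate
29 | (1R,2S)-2-{2-[(2R,3S)-3-(hydroxymethyl)-2-methyloxiran-2-yl]ethyl}-N-methoxy-N,3,3-trimethylcyclobutane-1-carboxamide | CON(C)C(=O)[C@@H]1CC(C)(C)[C@H]1CC[C@@]2(C)O[C@H]2CO | intermediate
30 | (1R,2S)-2-[(3R,4R)-3-hydroxy-4-(hydroxymethyl)-3-methylhept-6-en-1-yl]-N-methoxy-N,3,3-trimethylcyclobutane-1-carboxamide | CON(C)C(=O)[C@@H]1CC(C)(C)[C@H]1CC[C@@](C)(O)[C@H](CC=C)CO | intermediate
31 | 1-{(1R,2S)-2-[(3R,4R)-3-hydroxy-4-(hydroxymethyl)-3-methylhept-6-en-1-yl]-3,3-dimethylcyclobutyl}ethan-1-one | CC(=O)[C@@H]1CC(C)(C)[C@H]1CC[C@@](C)(O)[C@H](CC=C)CO | intermediate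
32 | β-hydroxy aldehyde from 31 (C6 = CHO) | CC(=O)[C@@H]1CC(C)(C)[C@H]1CC[C@@](C)(O)[C@H](CC=C)C=O | intermediate
33 | methyl E-enoate from 32 (C6=C7–C8O2Me) | CC(=O)[C@@H]1CC(C)(C)[C@H]1CC[C@@](C)(O)[C@H](CC=C)/C=C/C(=O)OC | intermediate
34 | saturated δ-hydroxy methyl ester from 33 | CC(=O)[C@@H]1CC(C)(C)[C@H]1CC[C@@](C)(O)[C@H](CC=C)CCC(=O)OC | intermediate
35 | δ-lactone: 6-{2-[trans-2-acetyl-4,4-dimethylcyclobutyl]ethyl}-6-methyl-5-(prop-2-en-1-yl)oxan-2-one, configuration as in SMILES | CC(=O)[C@@H]1CC(C)(C)[C@H]1CC[C@@]2(C)OC(=O)CC[C@H]2CC=C | intermediate
36 | alkenyl triflate of 35 (C2(OTf)=C1H2) | C=C(OS(=O)(=O)C(F)(F)F)[C@@H]1CC(C)(C)[C@H]1CC[C@@]2(C)OC(=O)CC[C@H]2CC=C | intermediate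
37 | aldehyde from 36 (C3 = CHO) | C=C(OS(=O)(=O)C(F)(F)F)[C@@H]1CC(C)(C)[C@H]1CC[C@@]2(C)OC(=O)CC[C@H]2CC=O | intermediate
38 | tricyclic lactone with nine-membered ring, exocyclic methylene and C3–OH (C3 epimers) | C=C1C(O)C[C@@H]2CCC(=O)O[C@]2(C)CC[C@H]2[C@H]1CC2(C)C | intermediate
39 | methyl carbonate of 38 | C=C1C(OC(=O)OC)C[C@@H]2CCC(=O)O[C@]2(C)CC[C@H]2[C@H]1CC2(C)C | intermediate
40 | tricyclic lactone with exocyclic methylene (C3 = CH2) | C=C1CC[C@@H]2CCC(=O)O[C@]2(C)CC[C@H]2[C@H]1CC2(C)C | intermediate
41 | ketene acetal triflate of 40 | C=C1CC[C@@H]2CC=C(OS(=O)(=O)C(F)(F)F)O[C@]2(C)CC[C@H]2[C@H]1CC2(C)C | intermediate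
42 | pyranyl trimethylstannane (Sn on C8) | C=C1CC[C@@H]2CC=C([Sn](C)(C)C)O[C@]2(C)CC[C@H]2[C@H]1CC2(C)C | intermediate
43 | dienone from 16, 42 and CO | C=C1CC[C@@H]2CC=C(O[C@]2(C)CC[C@H]2[C@H]1CC2(C)C)C(=O)C1=C(C)[C@@H]2C[C@@](C)(C(=O)OC)C[C@@H]2C1 | intermediate
44 | methyl ester of the target | C=C1CC[C@@H]2CC3=C(O[C@]2(C)CC[C@H]2[C@H]1CC2(C)C)C(=O)[C@@H]1C[C@H]2C[C@](C)(C(=O)OC)C[C@H]2[C@]31C | intermediate
45 | CNP0483070.1 | C=C1CC[C@@H]2CC3=C(O[C@]2(C)CC[C@H]2[C@H]1CC2(C)C)C(=O)[C@@H]1C[C@H]2C[C@](C)(C(=O)O)C[C@H]2[C@]31C | target

## Step count and least certain steps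

Total: 34 steps. Longest linear sequence: 21 steps (13–17, 19–31, 32–34, from 17). The triquinane branch has 12 steps before the union; step 18 is a one-step side branch.

**Step 3 (key step).** The most likely failure is insufficient enantioface discrimination at C24, or loss of material to CO-free cycloisomerisation when CO is too scarce and to catalyst saturation when it is too abundant. Fallback, from 5 back to 7: an early-metal Pauson–Khand reaction with the ansa-titanocene ethylenebis(tetrahydroindenyl)titanium dicarbonyl, (EBTHI)Ti(CO)2, used as whichever enantiomer gives (3aR)-7, in toluene under CO at 90 °C. A divalent titanium centre forms a titanacyclopentene and the C2-symmetric metallocene, not a bisphosphine, discriminates the alkene faces. This changes the metal, the ligand class and the enantio-determining species, and the gem-diester enyne is a standard substrate for it. No new compound is made (F0).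

**Step 6.** Hydroxide may not discriminate the two esters well enough, or may give the half-ester of the wrong face. Fallback, from 9 back to 10: the stereocentre is set by the face of a C–C bond formation and not by ester discrimination. Krapcho dealkoxycarbonylation of 9 (LiCl, wet DMSO, 150 °C) gives the mono-ester ketal F1. Its lithium enolate (LiN(iPr)2, THF, −78 °C) is carboxylated with CO2, which approaches from the open convex face and pushes the existing ester into the concave position; this gives 10 directly.

**Step 27.** Closure of a nine-membered ring competes with intermolecular coupling and with reduction of the alkenyl–metal species before it finds the aldehyde. Fallback, from 37 back to 40: an sp3–sp2 cross-coupling that needs no later deoxygenation. NaBH4 reduces the aldehyde to the primary alcohol F2. I2/PPh3/imidazole gives the iodide F3. Zinc dust with LiCl in THF gives the alkylzinc iodide F4, which is inert to the lactone. Intramolecular Negishi coupling with the alkenyl triflate (Pd(PPh3)4, THF/DMF, high dilution, 50 °C) forms C2–C3 and gives 40, bypassing 38 and 39.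

**Step 32.** The hindered tetrasubstituted triflate may couple with the reactive α-alkoxy stannane before CO has inserted (direct coupling), or stall at the acyl palladium stage. Fallback, from 16 and 42 back to 43: the carbonyl carbon is placed on the triquinane half first. Palladium-catalysed formylation of 16 (Pd(PPh3)4, CO, Bu3SnH, THF, 50 °C) gives the enal F5. Tin–lithium exchange of 42 (MeLi, THF, −78 °C) gives the 6-lithio dihydropyran F6, which adds to the aldehyde much faster than to the hindered ester and gives the bis-allylic carbinol F7. Oxidation with MnO2 or buffered Dess–Martin periodinane gives 43.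

**Step 33.** Closure onto the fully substituted C33 may be slow, and forcing it with stronger acid risks protonation of the exocyclic alkene (isomerisation or cyclobutylcarbinyl ring expansion), hydration of the enol ether, or proton loss towards C23 instead of C7. Fallback, from 43 back to 44: the ring is closed without acid by excited-state 4π electrocyclisation. Irradiation of 43 (350 nm, Pyrex, MeCN, rt) is followed by tautomerisation with a trace of Et3N. The elementary step changes from a ground-state cationic closure to a photochemical one in neutral medium, the face of C33 is still dictated by ring A, and C7 returns to sp2, so the same product is expected. No new compound is made (F0).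

## Further compounds

F0 | step 3 | none | none
F1 | step 6 | ketal mono-ester lacking one carboxyl (C26–H, epimers) | O1CCOC12C[C@H]3CC(C(=O)OC)C[C@H]3[C@H]2C
F2 | step 27 | primary alcohol from 37 (C3 = CH2OH) | C=C(OS(=O)(=O)C(F)(F)F)[C@@H]1CC(C)(C)[C@H]1CC[C@@]2(C)OC(=O)CC[C@H]2CCO
F3 | step 27 | primary iodide from F2 | C=C(OS(=O)(=O)C(F)(F)F)[C@@H]1CC(C)(C)[C@H]1CC[C@@]2(C)OC(=O)CC[C@H]2CCI
F4 | step 27 | alkylzinc iodide from F3 | C=C(OS(=O)(=O)C(F)(F)F)[C@@H]1CC(C)(C)[C@H]1CC[C@@]2(C)OC(=O)CC[C@H]2CC[Zn]I
F5 | step 32 | enal from 16 (CHO on C22) | O=CC1=C(C)[C@@H]2C[C@@](C)(C(=O)OC)C[C@@H]2C1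
F6 | step 32 | 6-lithio dihydropyran from 42 | C=C1CC[C@@H]2CC=C([Li])O[C@]2(C)CC[C@H]2[C@H]1CC2(C)C
F7 | step 32 | bis-allylic carbinol (C20–OH, epimers) | C=C1CC[C@@H]2CC=C(O[C@]2(C)CC[C@H]2[C@H]1CC2(C)C)C(O)C1=C(C)[C@@H]2C[C@@](C)(C(=O)OC)C[C@@H]2C1
F0 | step 33 | none | none
A1 | alternative 1 | cyclononane C4 carboxylic acid fused to the dihydropyran and the cyclobutane | C=C1C[C@H](C(=O)O)[C@@H]2CC=CO[C@]2(C)CC[C@H]2[C@H]1CC2(C)C
A2 | alternative 1 | eleven-membered allylic lactone | C=C1COC(=O)C[C@@H]2CC=CO[C@]2(C)CC[C@H]2[C@H]1CC2(C)C
A3 | alternative 2 | (E)-cyclobutylidene acetate of the geranyl chain | CC(=O)OC/C=C(\C)CC[C@@H]1C(C)(C)C/C1=C\C(=O)OCC(F)(F)F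
A4 | alternative 2 | geranyl acetate | CC(C)=CCC/C(C)=C/COC(C)=O
A5 | alternative 2 | 2,2,2-trifluoroethyl buta-2,3-dienoate | C=C=CC(=O)OCC(F)(F)F
A6 | alternative 3 | trans-7,7-dimethylbicyclo[4.2.0]octan-2-one | O=C1CCC[C@H]2[C@H]1CC2(C)C
A7 | alternative 3 | cyclohex-2-enone | O=C1C=CCCC1
A8 | alternative 3 | isobutylene | C=C(C)C
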